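## Retrosynthetic overview

1. Target 38 comes from global desilylation of enone 37. The ten-membered carbocycle is the last ring formed, closed at C3–C4 by an intramolecular Nozaki–Hiyama–Kishi reaction of a (Z)-vinyl iodide onto the C3 aldehyde, followed by oxidation.
2. The cis-fused α-methylene-γ-butyrolactone is the first ring formed. It arises by lactonisation of the γ-hydroxy ester from the key intermolecular indium-mediated carbonyl allylation (C6–C7 bond) of (Z)-β-iodoenal 26 with 2-(bromomethyl)enoate 21. The C8 ester is added afterwards.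
3. Bromide 21 comes from aldehyde 18 (Baylis–Hillman, then SN2′ bromination). The C1/C10 anti-diol comes from Shi epoxidation and invertive hydrolysis of an E-trisubstituted alkene (Negishi carboalumination, oxirane trapping). C8 comes from (R)-epichlorohydrin.
4. Enal 26 comes from but-2-yne-1,4-diol (Red-Al/I2, then MnO2).

Assumption: the target is the open keto-diol as drawn (it may equilibrate with its C3/C10 hemiketal). Carbon labels in the Why lines: C1 CHOH, C2 CH2, C3 C=O, C4 =C(CH2OH), C5 =CH, C6 CH–O(lactone), C7 ring-fusion CH, C8 CH–O-acyl, C9 CH2, C10 C(CH3)OH, C11/C12/C13 lactone C(=)/C=O/=CH2, C14 CH3, C15 CH2OH.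

## Route

Step 1
Reactants: 1 (R)-epichlorohydrin; 2 ethynyltrimethylsilane
Product: 4 (2R)-1-chloro-5-(trimethylsilyl)pent-4-yn-2-ol, via lithium (trimethylsilyl)acetylide 3 (not isolated)
Conditions: 2, n-BuLi, THF, −78 °C; BF3·OEt2; then 1, −78 °C; aq. work-up
Reagents that add atoms: none
Why: BF3-promoted (Yamaguchi) epoxide opening by the acetylide occurs at the unsubstituted CH2 (C9), so the C–O bond of the stereocentre (future C8, R) is untouched and the C–Cl bond is kept for step 2.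

Step 2
Reactants: 4 (2R)-1-chloro-5-(trimethylsilyl)pent-4-yn-2-ol
Product: 6 (3R)-6-(trimethylsilyl)hex-1-en-5-yn-3-ol, via terminal epoxide 5 (not isolated)
Conditions: Me3S+ I− (4 equiv), n-BuLi (3.9 equiv), THF, −20 °C to rt
Reagents that add atoms: trimethylsulfonium iodide, C[S+](C)C.[I-]
Why: Excess dimethylsulfonium methylide closes the chlorohydrin to epoxide 5, opens it at CH2 and eliminates Me2S (one-carbon epoxide-to-allylic-alcohol homologation), so the C8–O bond is never broken and the vinyl group serves as a masked C7 aldehyde.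

Step 3
Reactants: 6 (3R)-6-(trimethylsilyl)hex-1-en-5-yn-3-ol
Product: 8 1-({[(3R)-hex-1-en-5-yn-3-yl]oxy}methyl)-4-methoxybenzene, via PMB-protected silylalkyne 7 (not isolated)
Conditions: NaH, PMBCl, Bu4NI (cat.), THF/DMF, 0 °C to rt; then K2CO3, MeOH, rt
Reagents that add atoms: 4-methoxybenzyl chloride, COc1ccc(CCl)cc1
Why: Williamson etherification of the secondary alkoxide followed by base-mediated protiodesilylation of the alkynylsilane; no bond to the stereocentre is touched.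

Step 4
Reactants: 8 1-({[(3R)-hex-1-en-5-yn-3-yl]oxy}methyl)-4-methoxybenzene; 9 oxirane
Product: 12 (3E,6R)-6-[(4-methoxybenzyl)oxy]-4-methylocta-3,7-dien-1-ol, via (E)-alkenyldimethylalane 10 (not isolated), via lithium alkenyl(butyl)dimethylaluminate 11 (not isolated)
Conditions: Me3Al (3 equiv), Cp2ZrCl2 (0.3 equiv), CH2Cl2, 0 °C to rt; then n-BuLi, THF/hexane, −78 °C; then 9, −78 °C to rt; aq. work-up
Reagents that add atoms: trimethylaluminium, C[Al](C)C
Why: Negishi Zr-catalysed syn-carboalumination puts CH3 (C14) on the internal and Al on the terminal alkyne carbon, and the derived alanate opens oxirane with retention of alkene geometry, giving the E-trisubstituted alkene (C2 trans to C9) with C2 and C3 in place.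

Step 5
Reactants: 12 (3E,6R)-6-[(4-methoxybenzyl)oxy]-4-methylocta-3,7-dien-1-ol
Product: 13 (3E,6R)-1,6-bis[(4-methoxybenzyl)oxy]-4-methylocta-3,7-diene
Conditions: NaH, PMBCl, Bu4NI (cat.), DMF, 0 °C to rt
Reagents that add atoms: 4-methoxybenzyl chloride, COc1ccc(CCl)cc1
Why: Williamson etherification protects the primary C3 hydroxyl as an acid-stable, poorly participating ether for the epoxide hydrolysis in step 7.

Step 6
Reactants: 13 (3E,6R)-1,6-bis[(4-methoxybenzyl)oxy]-4-methylocta-3,7-diene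
Product: 14 (2R,3R)-2-{(2R)-2-[(4-methoxybenzyl)oxy]but-3-en-1-yl}-3-{2-[(4-methoxybenzyl)oxy]ethyl}-2-methyloxirane
Conditions: D-fructose-derived Shi ketone (0.3 equiv), Oxone, K2CO3, Bu4NHSO4, MeCN/DMM, aq. Na2B4O7–EDTA buffer (pH 10.5), 0 °C
Reagents that add atoms: Oxone (potassium peroxymonosulfate; oxygen delivered through the catalyst dioxirane), [K+].[O-]S(=O)(=O)OO
Why: Shi asymmetric epoxidation (spiro dioxirane transition state) is reagent-controlled for E-trisubstituted alkenes, the D-fructose ketone giving the (R,R)-epoxide, i.e. the target C1–O bond, while the monosubstituted vinyl group does not react.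

Step 7
Reactants: 14 (2R,3R)-2-{(2R)-2-[(4-methoxybenzyl)oxy]but-3-en-1-yl}-3-{2-[(4-methoxybenzyl)oxy]ethyl}-2-methyloxirane
Product: 15 (3R,4S,6R)-1,6-bis[(4-methoxybenzyl)oxy]-4-methyloct-7-ene-3,4-diol
Conditions: HClO4 (cat., ca. 0.05 M), THF/H2O (2:1), 0 °C
Reagents that add atoms: water, O
Why: Acid-catalysed epoxide hydrolysis: water attacks the tertiary carbon C10 with inversion (anti opening) while the C1–O bond is retained, converting the trans-epoxide into the erythro 1R,10S diol of the target.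

Step 8
Reactants: 15 (3R,4S,6R)-1,6-bis[(4-methoxybenzyl)oxy]-4-methyloct-7-ene-3,4-diol
Product: 16 (3R,4S,6R)-1,6-bis[(4-methoxybenzyl)oxy]-4-methyl-3,4-bis[(triethylsilyl)oxy]oct-7-ene
Conditions: TESOTf (3 equiv), 2,6-lutidine, CH2Cl2, −78 to 0 °C
Reagents that add atoms: triethylsilyl trifluoromethanesulfonate, CC[Si](CC)(CC)OS(=O)(=O)C(F)(F)F
Why: Silyl triflate/lutidine silylates both the secondary and the hindered tertiary hydroxyl, masking C10–OH so that it cannot form a lactol with the later C3 aldehyde.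

Step 9
Reactants: 16 (3R,4S,6R)-1,6-bis[(4-methoxybenzyl)oxy]-4-methyl-3,4-bis[(triethylsilyl)oxy]oct-7-ene
Product: 18 (2R,4S,5R)-2,7-bis[(4-methoxybenzyl)oxy]-4-methyl-4,5-bis[(triethylsilyl)oxy]heptanal, via vicinal diol 17 (not isolated)
Conditions: K2OsO4·2H2O (2 mol%), NaIO4 (4 equiv), 2,6-lutidine, dioxane/H2O (3:1), rt
Reagents that add atoms: sodium periodate (terminal oxidant; oxygen transferred through catalytic osmium tetroxide), [Na+].[O-]I(=O)(=O)=O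
Why: Lemieux–Johnson oxidation (catalytic dihydroxylation then periodate glycol cleavage, lutidine-buffered) cuts only the terminal vinyl group to the α-alkoxy aldehyde (C7) without base, so C8 is not epimerised.

Step 10
Reactants: 18 (2R,4S,5R)-2,7-bis[(4-methoxybenzyl)oxy]-4-methyl-4,5-bis[(triethylsilyl)oxy]heptanal; 19 methyl acrylate
Product: 20 methyl (4R,6S,7R)-3-hydroxy-4,9-bis[(4-methoxybenzyl)oxy]-6-methyl-2-methylidene-6,7-bis[(triethylsilyl)oxy]nonanoate (mixture of C3 epimers)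
Conditions: 19 (10 equiv), DABCO (1 equiv), dioxane/H2O (1:1), rt, 2–4 d
Reagents that add atoms: none
Why: Morita–Baylis–Hillman reaction joins the acrylate α-carbon (C11) to the aldehyde carbon (C7); the new carbinol configuration is irrelevant because that carbon becomes sp2 in step 11.

Step 11
Reactants: 20 methyl (4R,6S,7R)-3-hydroxy-4,9-bis[(4-methoxybenzyl)oxy]-6-methyl-2-methylidene-6,7-bis[(triethylsilyl)oxy]nonanoate
Product: 21 methyl (2Z,4R,6S,7R)-2-(bromomethyl)-4,9-bis[(4-methoxybenzyl)oxy]-6-methyl-6,7-bis[(triethylsilyl)oxy]non-2-enoate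
Conditions: NBS, Me2S, CH2Cl2, 0 °C to rt
Reagents that add atoms: N-bromosuccinimide, O=C1CCC(=O)N1Br
Why: The bromosulfonium reagent activates the allylic hydroxyl (Corey–Kim type) and bromide attacks in an SN2′ sense, giving the conjugated, thermodynamically preferred (Z)-2-(bromomethyl)enoate (side chain trans to the ester).

Step 12
Reactants: 22 but-2-yne-1,4-diol
Product: 23 4-{[tert-butyl(dimethyl)silyl]oxy}but-2-yn-1-ol
Conditions: 22 (3 equiv), TBSCl (1 equiv), imidazole, DMF/THF, 0 °C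
Reagents that add atoms: tert-butyl(chloro)dimethylsilane, CC(C)(C)[Si](C)(C)Cl
Why: Statistical monosilylation of a cheap symmetrical diol used in excess.

Step 13
Reactants: 23 4-{[tert-butyl(dimethyl)silyl]oxy}but-2-yn-1-ol
Product: 25 (2Z)-4-{[tert-butyl(dimethyl)silyl]oxy}-3-iodobut-2-en-1-ol, via cyclic alkenylaluminate 24 (not isolated)
Conditions: Red-Al, THF, 0 °C to rt; then I2, THF, −78 to 0 °C
Reagents that add atoms: iodine, II
Why: Hydroxyl-directed trans-hydroalumination places aluminium on the distal alkyne carbon in a five-membered alkenylaluminate, and iodinolysis with retention gives only the (Z)-3-iodoallylic alcohol (I cis to CH2OH, as needed for the cis ring alkene).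

Step 14
Reactants: 25 (2Z)-4-{[tert-butyl(dimethyl)silyl]oxy}-3-iodobut-2-en-1-ol
Product: 26 (2Z)-4-{[tert-butyl(dimethyl)silyl]oxy}-3-iodobut-2-enal
Conditions: MnO2 (15 equiv), CH2Cl2, rt, dark; used at once
Reagents that add atoms: none
Why: MnO2 oxidises the allylic alcohol to the enal under neutral heterogeneous conditions that preserve the labile (Z)-β-iodoenal geometry.

Step 15
Reactants: 21 methyl (2Z,4R,6S,7R)-2-(bromomethyl)-4,9-bis[(4-methoxybenzyl)oxy]-6-methyl-6,7-bis[(triethylsilyl)oxy]non-2-enoate; 26 (2Z)-4-{[tert-butyl(dimethyl)silyl]oxy}-3-iodobut-2-enal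
Product: 28 methyl (3S,4R,5Z)-3-{(1R,3S,4R)-1,6-bis[(4-methoxybenzyl)oxy]-3-methyl-3,4-bis[(triethylsilyl)oxy]hexyl}-7-{[tert-butyl(dimethyl)silyl]oxy}-4-hydroxy-6-iodo-2-methylidenehept-5-enoate, via allylindium(I) species 27 (not isolated)
Conditions: In powder (1.5 equiv), 26 (1.3 equiv), THF/H2O (3:1), rt
Reagents that add atoms: none
Why: Indium-mediated Barbier carbonyl allylation through a Zimmerman–Traxler chair: the (Z)-allylindium adds through its γ-carbon to give the syn adduct, and with H-8 in the alkene plane (A(1,3) strain) the indium-bound aldehyde is delivered to the face bearing the coordinating PMB ether, anti to the C9 chain, which sets C6 and C7 (6,7-syn, 7,8-anti).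

Step 16
Reactants: 28 methyl (3S,4R,5Z)-3-{(1R,3S,4R)-1,6-bis[(4-methoxybenzyl)oxy]-3-methyl-3,4-bis[(triethylsilyl)oxy]hexyl}-7-{[tert-butyl(dimethyl)silyl]oxy}-4-hydroxy-6-iodo-2-methylidenehept-5-enoate
Product: 29 (4R,5R)-5-[(1Z)-3-{[tert-butyl(dimethyl)silyl]oxy}-2-iodoprop-1-en-1-yl]-4-{(1R,3S,4R)-1,6-bis[(4-methoxybenzyl)oxy]-3-methyl-3,4-bis[(triethylsilyl)oxy]hexyl}-3-methylideneoxolan-2-one
Conditions: PPTS (0.3 equiv), toluene, 50 °C
Reagents that add atoms: none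
Why: Acid-catalysed lactonisation (intramolecular transesterification) by the only free hydroxyl (C6–OH) closes the cis-4,5-disubstituted α-methylene-γ-butyrolactone without touching either stereocentre.

Step 17
Reactants: 29 (4R,5R)-5-[(1Z)-3-{[tert-butyl(dimethyl)silyl]oxy}-2-iodoprop-1-en-1-yl]-4-{(1R,3S,4R)-1,6-bis[(4-methoxybenzyl)oxy]-3-methyl-3,4-bis[(triethylsilyl)oxy]hexyl}-3-methylideneoxolan-2-one
Product: 30 (4R,5R)-5-[(1Z)-3-{[tert-butyl(dimethyl)silyl]oxy}-2-iodoprop-1-en-1-yl]-4-{(1R,3S,4R)-1,6-dihydroxy-3-methyl-3,4-bis[(triethylsilyl)oxy]hexyl}-3-methylideneoxolan-2-one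
Conditions: DDQ (3 equiv), CH2Cl2/pH 7 buffer (10:1), 0 °C
Reagents that add atoms: none
Why: Oxidative PMB cleavage with DDQ removes both benzylic ethers as anisaldehyde and leaves the silyl ethers, vinyl iodide and acrylate intact.

Step 18
Reactants: 30 (4R,5R)-5-[(1Z)-3-{[tert-butyl(dimethyl)silyl]oxy}-2-iodoprop-1-en-1-yl]-4-{(1R,3S,4R)-1,6-dihydroxy-3-methyl-3,4-bis[(triethylsilyl)oxy]hexyl}-3-methylideneoxolan-2-one
Product: 31 (3R,4S,6R)-6-hydroxy-6-{(2R,3R)-2-[(1Z)-3-{[tert-butyl(dimethyl)silyl]oxy}-2-iodoprop-1-en-1-yl]-4-methylidene-5-oxooxolan-3-yl}-4-methyl-3,4-bis[(triethylsilyl)oxy]hexanal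
Conditions: TEMPO (0.2 equiv), PhI(OAc)2 (1.3 equiv), CH2Cl2, rt
Reagents that add atoms: none
Why: The TEMPO/PhI(OAc)2 oxoammonium oxidation converts the primary C3 alcohol to the aldehyde much faster than it touches the hindered secondary C8 alcohol and does not over-oxidise.

Step 19
Reactants: 31 (3R,4S,6R)-6-hydroxy-6-{(2R,3R)-2-[(1Z)-3-{[tert-butyl(dimethyl)silyl]oxy}-2-iodoprop-1-en-1-yl]-4-methylidene-5-oxooxolan-3-yl}-4-methyl-3,4-bis[(triethylsilyl)oxy]hexanal; 32 (2R)-2-methylbutanoic acid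
Product: 34 (1R,3S,4R)-1-{(2R,3R)-2-[(1Z)-3-{[tert-butyl(dimethyl)silyl]oxy}-2-iodoprop-1-en-1-yl]-4-methylidene-5-oxooxolan-3-yl}-3-methyl-6-oxo-3,4-bis[(triethylsilyl)oxy]hexyl (2R)-2-methylbutanoate, via O-acylisourea 33 (not isolated)
Conditions: 32 (2 equiv), DCC, DMAP (0.2 equiv), CH2Cl2, 0 °C to rt
Reagents that add atoms: none
Why: Steglich esterification acylates C8–OH with retention at the carbinol carbon and at the non-activated α-stereocentre of the acid.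

Step 20
Reactants: 34 (1R,3S,4R)-1-{(2R,3R)-2-[(1Z)-3-{[tert-butyl(dimethyl)silyl]oxy}-2-iodoprop-1-en-1-yl]-4-methylidene-5-oxooxolan-3-yl}-3-methyl-6-oxo-3,4-bis[(triethylsilyl)oxy]hexyl (2R)-2-methylbutanoate
Product: 36 (3aR,4R,6S,7R,9RS,10Z,11aS)-10-({[tert-butyl(dimethyl)silyl]oxy}methyl)-9-hydroxy-6-methyl-3-methylidene-2-oxo-6,7-bis[(triethylsilyl)oxy]-2,3,3a,4,5,6,7,8,9,11a-decahydrocyclodeca[b]furan-4-yl (2R)-2-methylbutanoate, via alkenylchromium(III) dichloride 35 (not isolated)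
Conditions: CrCl2 (15 equiv), NiCl2 (1 mol% of Cr), degassed DMSO, 0.003 M (syringe pump), rt
Reagents that add atoms: none
Why: Intramolecular Nozaki–Hiyama–Kishi reaction: the Ni-catalysed alkenylchromium forms with retention of the Z geometry and adds chemoselectively to the aldehyde under high dilution, closing the ten-membered ring at C3–C4; both C3 carbinol epimers converge in step 21.

Step 21
Reactants: 36 (3aR,4R,6S,7R,9RS,10Z,11aS)-10-({[tert-butyl(dimethyl)silyl]oxy}methyl)-9-hydroxy-6-methyl-3-methylidene-2-oxo-6,7-bis[(triethylsilyl)oxy]-2,3,3a,4,5,6,7,8,9,11a-decahydrocyclodeca[b]furan-4-yl (2R)-2-methylbutanoate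
Product: 37 (3aR,4R,6S,7R,10Z,11aS)-10-({[tert-butyl(dimethyl)silyl]oxy}methyl)-6-methyl-3-methylidene-2,9-dioxo-6,7-bis[(triethylsilyl)oxy]-2,3,3a,4,5,6,7,8,9,11a-decahydrocyclodeca[b]furan-4-yl (2R)-2-methylbutanoate
Conditions: Dess–Martin periodinane, NaHCO3, CH2Cl2, 0 °C to rt
Reagents that add atoms: none
Why: Buffered Dess–Martin oxidation of the allylic alcohol gives the (Z)-enone without touching any stereocentre or the β-silyloxy group.

Step 22
Reactants: 37 (3aR,4R,6S,7R,10Z,11aS)-10-({[tert-butyl(dimethyl)silyl]oxy}methyl)-6-methyl-3-methylidene-2,9-dioxo-6,7-bis[(triethylsilyl)oxy]-2,3,3a,4,5,6,7,8,9,11a-decahydrocyclodeca[b]furan-4-yl (2R)-2-methylbutanoate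
Product: 38 (3aR,4R,6S,7R,10Z,11aS)-6,7-dihydroxy-10-(hydroxymethyl)-6-methyl-3-methylidene-2,9-dioxo-2,3,3a,4,5,6,7,8,9,11a-decahydrocyclodeca[b]furan-4-yl (2R)-2-methylbutanoate
Conditions: HF·pyridine, pyridine, THF, 0 °C to rt
Reagents that add atoms: none
Why: Pyridine-buffered HF cleaves the three silyl ethers (fluoride-driven desilylation) under near-neutral conditions that spare the β-hydroxy ketone, both esters and the α-methylene lactone.

## Compound list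

1 | (R)-epichlorohydrin, (2R)-2-(chloromethyl)oxirane | ClC[C@H]1CO1 | starting material
2 | ethynyltrimethylsilane | C#C[Si](C)(C)C | starting material
3 | lithium (trimethylsilyl)acetylide | [Li]C#C[Si](C)(C)C | intermediate
4 | (2R)-1-chloro-5-(trimethylsilyl)pent-4-yn-2-ol | C[Si](C)(C)C#CC[C@@H](O)CCl | intermediate
5 | trimethyl{3-[(2R)-oxiran-2-yl]prop-1-yn-1-yl}silane | C[Si](C)(C)C#CC[C@@H]1CO1 | intermediate
6 | (3R)-6-(trimethylsilyl)hex-1-en-5-yn-3-ol | C[Si](C)(C)C#CC[C@@H](O)C=C | intermediate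
7 | {(4R)-4-[(4-methoxybenzyl)oxy]hex-5-en-1-yn-1-yl}trimethylsilane | C[Si](C)(C)C#CC[C@@H](OCc1ccc(OC)cc1)C=C | intermediate
8 | 1-({[(3R)-hex-1-en-5-yn-3-yl]oxy}methyl)-4-methoxybenzene | C#CC[C@@H](OCc1ccc(OC)cc1)C=C | intermediate
9 | oxirane | C1CO1 | starting material
10 | {(1E,4R)-4-[(4-methoxybenzyl)oxy]-2-methylhexa-1,5-dien-1-yl}dimethylalumane | C[Al](C)/C=C(\C)C[C@@H](OCc1ccc(OC)cc1)C=C | intermediate
11 | lithium butyl{(1E,4R)-4-[(4-methoxybenzyl)oxy]-2-methylhexa-1,5-dien-1-yl}dimethylaluminate | [Li+].CCCC[Al-](C)(C)/C=C(\C)C[C@@H](OCc1ccc(OC)cc1)C=C | intermediate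
12 | (3E,6R)-6-[(4-methoxybenzyl)oxy]-4-methylocta-3,7-dien-1-ol | OCC/C=C(\C)C[C@@H](OCc1ccc(OC)cc1)C=C | intermediate
13 | (3E,6R)-1,6-bis[(4-methoxybenzyl)oxy]-4-methylocta-3,7-diene | COc1ccc(COCC/C=C(\C)C[C@@H](OCc2ccc(OC)cc2)C=C)cc1 | intermediate
14 | (2R,3R)-2-{(2R)-2-[(4-methoxybenzyl)oxy]but-3-en-1-yl}-3-{2-[(4-methoxybenzyl)oxy]ethyl}-2-methyloxirane | COc1ccc(COCC[C@H]2O[C@]2(C)C[C@@H](OCc3ccc(OC)cc3)C=C)cc1 | intermediate
15 | (3R,4S,6R)-1,6-bis[(4-methoxybenzyl)oxy]-4-methyloct-7-ene-3,4-diol | COc1ccc(COCC[C@@H](O)[C@@](C)(O)C[C@@H](OCc2ccc(OC)cc2)C=C)cc1 | intermediate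
16 | (3R,4S,6R)-1,6-bis[(4-methoxybenzyl)oxy]-4-methyl-3,4-bis[(triethylsilyl)oxy]oct-7-ene | COc1ccc(COCC[C@@H](O[Si](CC)(CC)CC)[C@@](C)(O[Si](CC)(CC)CC)C[C@@H](OCc2ccc(OC)cc2)C=C)cc1 | intermediate
17 | (3R,5S,6R)-3,8-bis[(4-methoxybenzyl)oxy]-5-methyl-5,6-bis[(triethylsilyl)oxy]octane-1,2-diol (C2 epimers) | COc1ccc(COCC[C@@H](O[Si](CC)(CC)CC)[C@@](C)(O[Si](CC)(CC)CC)C[C@@H](OCc2ccc(OC)cc2)C(O)CO)cc1 | intermediate
18 | (2R,4S,5R)-2,7-bis[(4-methoxybenzyl)oxy]-4-methyl-4,5-bis[(triethylsilyl)oxy]heptanal | COc1ccc(COCC[C@@H](O[Si](CC)(CC)CC)[C@@](C)(O[Si](CC)(CC)CC)C[C@@H](OCc2ccc(OC)cc2)C=O)cc1 | intermediate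
19 | methyl acrylate | C=CC(=O)OC | starting material
20 | methyl (4R,6S,7R)-3-hydroxy-4,9-bis[(4-methoxybenzyl)oxy]-6-methyl-2-methylidene-6,7-bis[(triethylsilyl)oxy]nonanoate (C3 epimers) | COc1ccc(COCC[C@@H](O[Si](CC)(CC)CC)[C@@](C)(O[Si](CC)(CC)CC)C[C@@H](OCc2ccc(OC)cc2)C(O)C(=C)C(=O)OC)cc1 | intermediate
21 | methyl (2Z,4R,6S,7R)-2-(bromomethyl)-4,9-bis[(4-methoxybenzyl)oxy]-6-methyl-6,7-bis[(triethylsilyl)oxy]non-2-enoate | COc1ccc(COCC[C@@H](O[Si](CC)(CC)CC)[C@@](C)(O[Si](CC)(CC)CC)C[C@@H](OCc2ccc(OC)cc2)/C=C(\CBr)C(=O)OC)cc1 | intermediate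
22 | but-2-yne-1,4-diol | OCC#CCO | starting material
23 | 4-{[tert-butyl(dimethyl)silyl]oxy}but-2-yn-1-ol | OCC#CCO[Si](C)(C)C(C)(C)C | intermediate
24 | sodium 3-({[tert-butyl(dimethyl)silyl]oxy}methyl)-2,2-bis(2-methoxyethoxy)-2,5-dihydro-1,2-oxaluminol-2-uide | [Na+].COCCO[Al-]1(OCCOC)OCC=C1CO[Si](C)(C)C(C)(C)C | intermediate
25 | (2Z)-4-{[tert-butyl(dimethyl)silyl]oxy}-3-iodobut-2-en-1-ol | OC/C=C(/CO[Si](C)(C)C(C)(C)C)I | intermediate
26 | (2Z)-4-{[tert-butyl(dimethyl)silyl]oxy}-3-iodobut-2-enal | O=C/C=C(/CO[Si](C)(C)C(C)(C)C)I | intermediate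
27 | allylindium(I) species from 21 (In in place of Br, Z) | COc1ccc(COCC[C@@H](O[Si](CC)(CC)CC)[C@@](C)(O[Si](CC)(CC)CC)C[C@@H](OCc2ccc(OC)cc2)/C=C(\C[In])C(=O)OC)cc1 | intermediate
28 | methyl (3S,4R,5Z)-3-{(1R,3S,4R)-1,6-bis[(4-methoxybenzyl)oxy]-3-methyl-3,4-bis[(triethylsilyl)oxy]hexyl}-7-{[tert-butyl(dimethyl)silyl]oxy}-4-hydroxy-6-iodo-2-methylidenehept-5-enoate | COc1ccc(COCC[C@@H](O[Si](CC)(CC)CC)[C@@](C)(O[Si](CC)(CC)CC)C[C@@H](OCc2ccc(OC)cc2)[C@@H](C(=C)C(=O)OC)[C@@H](O)/C=C(/CO[Si](C)(C)C(C)(C)C)I)cc1 | intermediate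
29 | (4R,5R)-5-[(1Z)-3-{[tert-butyl(dimethyl)silyl]oxy}-2-iodoprop-1-en-1-yl]-4-{(1R,3S,4R)-1,6-bis[(4-methoxybenzyl)oxy]-3-methyl-3,4-bis[(triethylsilyl)oxy]hexyl}-3-methylideneoxolan-2-one | C=C1C(=O)O[C@@H](/C=C(/CO[Si](C)(C)C(C)(C)C)I)[C@H]1[C@H](OCc1ccc(OC)cc1)C[C@](C)(O[Si](CC)(CC)CC)[C@H](O[Si](CC)(CC)CC)CCOCc1ccc(OC)cc1 | intermediate
30 | (4R,5R)-5-[(1Z)-3-{[tert-butyl(dimethyl)silyl]oxy}-2-iodoprop-1-en-1-yl]-4-{(1R,3S,4R)-1,6-dihydroxy-3-methyl-3,4-bis[(triethylsilyl)oxy]hexyl}-3-methylideneoxolan-2-one | C=C1C(=O)O[C@@H](/C=C(/CO[Si](C)(C)C(C)(C)C)I)[C@H]1[C@H](O)C[C@](C)(O[Si](CC)(CC)CC)[C@H](O[Si](CC)(CC)CC)CCO | intermediate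
31 | (3R,4S,6R)-6-hydroxy-6-{(2R,3R)-2-[(1Z)-3-{[tert-butyl(dimethyl)silyl]oxy}-2-iodoprop-1-en-1-yl]-4-methylidene-5-oxooxolan-3-yl}-4-methyl-3,4-bis[(triethylsilyl)oxy]hexanal | C=C1C(=O)O[C@@H](/C=C(/CO[Si](C)(C)C(C)(C)C)I)[C@H]1[C@H](O)C[C@](C)(O[Si](CC)(CC)CC)[C@H](O[Si](CC)(CC)CC)CC=O | intermediate
32 | (2R)-2-methylbutanoic acid | CC[C@@H](C)C(=O)O | starting material
33 | N,N'-dicyclohexyl-O-[(2R)-2-methylbutanoyl]isourea | CC[C@@H](C)C(=O)OC(=NC1CCCCC1)NC1CCCCC1 | intermediate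
34 | (1R,3S,4R)-1-{(2R,3R)-2-[(1Z)-3-{[tert-butyl(dimethyl)silyl]oxy}-2-iodoprop-1-en-1-yl]-4-methylidene-5-oxooxolan-3-yl}-3-methyl-6-oxo-3,4-bis[(triethylsilyl)oxy]hexyl (2R)-2-methylbutanoate | C=C1C(=O)O[C@@H](/C=C(/CO[Si](C)(C)C(C)(C)C)I)[C@H]1[C@H](OC(=O)[C@H](C)CC)C[C@](C)(O[Si](CC)(CC)CC)[C@H](O[Si](CC)(CC)CC)CC=O | intermediate
35 | alkenylchromium(III) dichloride from 34 (CrCl2 in place of I, Z) | C=C1C(=O)O[C@@H](/C=C(/CO[Si](C)(C)C(C)(C)C)[Cr](Cl)Cl)[C@H]1[C@H](OC(=O)[C@H](C)CC)C[C@](C)(O[Si](CC)(CC)CC)[C@H](O[Si](CC)(CC)CC)CC=O | intermediate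
36 | (3aR,4R,6S,7R,9RS,10Z,11aS)-10-({[tert-butyl(dimethyl)silyl]oxy}methyl)-9-hydroxy-6-methyl-3-methylidene-2-oxo-6,7-bis[(triethylsilyl)oxy]-2,3,3a,4,5,6,7,8,9,11a-decahydrocyclodeca[b]furan-4-yl (2R)-2-methylbutanoate | C=C1C(=O)O[C@H]2/C=C(/CO[Si](C)(C)C(C)(C)C)C(O)C[C@@H](O[Si](CC)(CC)CC)[C@@](C)(O[Si](CC)(CC)CC)C[C@@H](OC(=O)[C@H](C)CC)[C@@H]12 | intermediate
37 | (3aR,4R,6S,7R,10Z,11aS)-10-({[tert-butyl(dimethyl)silyl]oxy}methyl)-6-methyl-3-methylidene-2,9-dioxo-6,7-bis[(triethylsilyl)oxy]-2,3,3a,4,5,6,7,8,9,11a-decahydrocyclodeca[b]furan-4-yl (2R)-2-methylbutanoate | C=C1C(=O)O[C@H]2/C=C(/CO[Si](C)(C)C(C)(C)C)C(=O)C[C@@H](O[Si](CC)(CC)CC)[C@@](C)(O[Si](CC)(CC)CC)C[C@@H](OC(=O)[C@H](C)CC)[C@@H]12 | intermediate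
38 | (3aR,4R,6S,7R,10Z,11aS)-6,7-dihydroxy-10-(hydroxymethyl)-6-methyl-3-methylidene-2,9-dioxo-2,3,3a,4,5,6,7,8,9,11a-decahydrocyclodeca[b]furan-4-yl (2R)-2-methylbutanoate (CNP0263726.1) | C=C1C(=O)O[C@H]2/C=C(/CO)C(=O)C[C@@H](O)[C@@](C)(O)C[C@@H](OC(=O)[C@H](C)CC)[C@@H]12 | target

## Step count and risks

Total steps: 22. Longest linear sequence: 19 (steps 1–11, then 15–22); steps 12–14 make the second fragment.

Three steps most likely to fail:

Step 20 (ten-membered ring closure). The strained medium ring may form slowly, and the alkenylchromium carries an allylic lactone oxygen that could be lost. The fallback closes the carbocycle before the lactone and sets out from 28. Silylation of the C6 hydroxyl (TESOTf, 2,6-lutidine) gives the C6 triethylsilyl ether F2. DDQ then gives the C3,C8-diol F3. TEMPO/PhI(OAc)2 gives the hydroxy aldehyde F4. DCC/DMAP with 32 gives the C8 (2R)-2-methylbutanoate aldehyde F5. CrCl2/NiCl2 under high dilution closes the more flexible seco-ester to the cyclodecenol F6. Dess–Martin oxidation gives the cyclodecenone methyl ester F7. HF·pyridine then frees the tetrahydroxy ester F8, which lactonises through its C6 hydroxyl (PPTS) and so comes back to the route at 38.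

Step 15 (facial selectivity of the allylation at C7, and syn/anti ratio). The fallback replaces the substrate-controlled Barbier reaction by an allylboration and sets out from 21. Copper-catalysed borylation (B2pin2, CuCl/LiCl cat., KOAc, DMF) gives the pinacol 2-(methoxycarbonyl)allylboronate F1. F1 adds to 26 under Sc(OTf)3 catalysis through a tight boron-centred chair (Z-boronate gives syn). If needed the pinacol can be exchanged for a chiral diol to impose reagent control. After work-up this comes back to the route at 28.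

Step 10 (Baylis–Hillman reaction of a hindered α-alkoxy aldehyde: slow, with C8 epimerisation possible under prolonged amine exposure). The fallback sets out from 18 and uses vinylalumination instead of amine catalysis. Methyl propiolate with DIBAL-H/NMO in THF gives [1-(methoxycarbonyl)ethenyl]diisobutylalumane F9. F9 adds to 18 at 0 °C within hours without base and comes back to the route at 20.

Further compounds

F1 | step 15 | methyl (2E,4R,6S,7R)-4,9-bis[(4-methoxybenzyl)oxy]-6-methyl-2-[(4,4,5,5-tetramethyl-1,3,2-dioxaborolan-2-yl)methyl]-6,7-bis[(triethylsilyl)oxy]non-2-enoate | COc1ccc(COCC[C@@H](O[Si](CC)(CC)CC)[C@@](C)(O[Si](CC)(CC)CC)C[C@@H](OCc2ccc(OC)cc2)/C=C(\CB2OC(C)(C)C(C)(C)O2)C(=O)OC)cc1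
F2 | step 20 | C6 triethylsilyl ether of 28 | COc1ccc(COCC[C@@H](O[Si](CC)(CC)CC)[C@@](C)(O[Si](CC)(CC)CC)C[C@@H](OCc2ccc(OC)cc2)[C@@H](C(=C)C(=O)OC)[C@@H](O[Si](CC)(CC)CC)/C=C(/CO[Si](C)(C)C(C)(C)C)I)cc1
F3 | step 20 | C3,C8-diol from F2 (both PMB groups removed) | OCC[C@@H](O[Si](CC)(CC)CC)[C@@](C)(O[Si](CC)(CC)CC)C[C@@H](O)[C@@H](C(=C)C(=O)OC)[C@@H](O[Si](CC)(CC)CC)/C=C(/CO[Si](C)(C)C(C)(C)C)I
F4 | step 20 | C3 aldehyde, C8 alcohol from F3 | O=CC[C@@H](O[Si](CC)(CC)CC)[C@@](C)(O[Si](CC)(CC)CC)C[C@@H](O)[C@@H](C(=C)C(=O)OC)[C@@H](O[Si](CC)(CC)CC)/C=C(/CO[Si](C)(C)C(C)(C)C)I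
F5 | step 20 | C8 (2R)-2-methylbutanoate of F4 | O=CC[C@@H](O[Si](CC)(CC)CC)[C@@](C)(O[Si](CC)(CC)CC)C[C@@H](OC(=O)[C@H](C)CC)[C@@H](C(=C)C(=O)OC)[C@@H](O[Si](CC)(CC)CC)/C=C(/CO[Si](C)(C)C(C)(C)C)I
F6 | step 20 | seco-ester cyclodecenol (C3 epimers) from F5 | COC(=O)C(=C)[C@H]1[C@@H](O[Si](CC)(CC)CC)/C=C(/CO[Si](C)(C)C(C)(C)C)C(O)C[C@@H](O[Si](CC)(CC)CC)[C@@](C)(O[Si](CC)(CC)CC)C[C@H]1OC(=O)[C@H](C)CC
F7 | step 20 | seco-ester cyclodecenone from F6 | COC(=O)C(=C)[C@H]1[C@@H](O[Si](CC)(CC)CC)/C=C(/CO[Si](C)(C)C(C)(C)C)C(=O)C[C@@H](O[Si](CC)(CC)CC)[C@@](C)(O[Si](CC)(CC)CC)C[C@H]1OC(=O)[C@H](C)CC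
F8 | step 20 | desilylated tetrahydroxy methyl ester from F7 | COC(=O)C(=C)[C@H]1[C@@H](O)/C=C(/CO)C(=O)C[C@@H](O)[C@@](C)(O)C[C@H]1OC(=O)[C@H](C)CC
F9 | step 10 | [1-(methoxycarbonyl)ethenyl]diisobutylalumane | C=C(C(=O)OC)[Al](CC(C)C)CC(C)C
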